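**Plan**

1. Locants (daucane skeleton): C1 = methyl-bearing quaternary ring-fusion carbon, C2/C3 = ring CH2, C4 = isopropyl carbinol, C5 = ring-fusion CH, C6 = benzoyloxy carbon, C7 = CH2, C8=C9 = ring alkene (methyl on C8), C10 = angeloyloxy carbon.
2. Retrosynthetic cuts, in order: the two ester C–O bonds; C8=C9 (ring-closing metathesis); C6–C7 (methallyl + C6 acyl); C4–C5 of the five-membered ring; C1–C10 (allylboration).
3. Enabling feature: C4–OH is β to the C6 oxygen and cis to C6 on the cyclopentane, so C4–C5 is an aldol bond whose oxygen and acyl carbon can be tied into a cis-fused β-lactone.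
4. Forward: geranyl boronate + (R)-glyceraldehyde acetonide give the acyclic C1/C10 array; both alkenes become a keto acid; aldol-lactonization closes the five-membered ring; lactone opening, methallylation and metathesis close the seven-membered ring; reduction and two acylations finish.
5. Stereochemistry: C10 from the chiral-pool aldehyde (Felkin–Anh); C1 from the E-alkene through a chair transition state; C4 and C5 from the β-lactone and the quaternary C1; C6 from hydroxyl-directed hydride delivery in the bicycle; the Z-angelate is introduced intact.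

Key step: step 6

Remark: TBS = tert-butyldimethylsilyl; aldehyde 3 is used freshly distilled because it oligomerizes on standing.

**Step 1**
Reactants: 1 geranyl acetate
Product: 2 (E)-geranylboronic acid pinacol ester
Conditions: B2pin2, Ni(cod)2 (5 mol %), PCy3 (5 mol %), EtOAc, rt
Reagents that add atoms: bis(pinacolato)diboron, CC1(C)OB(OC1(C)C)B1OC(C)(C)C(C)(C)O1
Why: Allylic borylation of an allyl acetate through a π-allyl complex of zerovalent nickel should give the linear boronate with the E geometry retained, because the 3,3-disubstituted allyl terminus does not readily exchange its substituents; no stereocentre is formed.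

**Step 2**
Reactants: 2 (E)-geranylboronic acid pinacol ester; 3 (R)-2,2-dimethyl-1,3-dioxolane-4-carbaldehyde
Product: 4 (1S,2S)-1-[(4R)-2,2-dimethyl-1,3-dioxolan-4-yl]-2-ethenyl-2,6-dimethylhept-5-en-1-ol
Conditions: neat, 4 Å MS, rt then 40 °C; aq. NaHCO3 work-up
Reagents that add atoms: none
Why: Allylboration of an aldehyde by a γ,γ-disubstituted pinacol allylboronate through a closed Zimmerman–Traxler chair: the E reagent carries its methyl cis to boron and so should place methyl syn and the homoprenyl chain anti to the new hydroxyl at the quaternary C1, while the aldehyde is attacked on its Felkin–Anh face (anti to the α-oxygen, reinforced by the cis-methyl of the reagent), which sets C10.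

**Step 3**
Reactants: 4 homoallylic alcohol
Product: 5 TBS ether of 4
Conditions: TBSOTf, 2,6-lutidine, CH2Cl2, 0 °C
Reagents that add atoms: tert-butyldimethylsilyl triflate, CC(C)(C)[Si](C)(C)OS(=O)(=O)C(F)(F)F
Why: Silylation of the hindered secondary alcohol with the silyl triflate protects the C10 oxygen so that it cannot lactonize onto C6 later; no stereocentre changes.

**Step 4**
Reactants: 5 TBS ether
Product: 7 (3S)-3-{(S)-[(tert-butyldimethylsilyl)oxy][(4R)-2,2-dimethyl-1,3-dioxolan-4-yl]methyl}-3,7-dimethyloctane-1,6-diol (both epimers at the secondary carbinol), via bis(alkylborane) 6 (not isolated)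
Conditions: BH3·THF (excess), THF, 0 °C → rt; then NaOH, H2O2, 0 °C → rt
Reagents that add atoms: hydrogen peroxide, OO
Why: Hydroboration–oxidation should convert both alkenes anti-Markovnikov in one operation, the vinyl group into the primary C6 alcohol and the trisubstituted alkene into the secondary C4 alcohol; the C4 carbinol forms as an epimer mixture, which is irrelevant because it is oxidized in step 5.

**Step 5**
Reactants: 7 diol
Product: 8 (3S)-3-{(S)-[(tert-butyldimethylsilyl)oxy][(4R)-2,2-dimethyl-1,3-dioxolan-4-yl]methyl}-3,7-dimethyl-6-oxooctanoic acid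
Conditions: CrO3, H2SO4, H2O, acetone, 0 °C (Jones oxidation)
Reagents that add atoms: water, O
Why: Jones oxidation should take the primary alcohol to the acid (through the aldehyde hydrate) and the secondary alcohol to the isopropyl ketone at once; the acetone medium and low temperature should preserve the acetonide and the hindered silyl ether, and the quaternary C1 cannot epimerize.

**Step 6**
Reactants: 8 keto acid
Product: 10 (1R,2S,5R)-2-{(S)-[(tert-butyldimethylsilyl)oxy][(4R)-2,2-dimethyl-1,3-dioxolan-4-yl]methyl}-2-methyl-5-(propan-2-yl)-6-oxabicyclo[3.2.0]heptan-7-one, via tosyl mixed anhydride 9 (not isolated)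
Conditions: TsCl, 4-pyrrolidinopyridine, LiCl, iPr2NEt, CH2Cl2, rt (slow addition of 8)
Reagents that add atoms: none
Why: Tosyl chloride turns the acid into mixed anhydride 9, 4-pyrrolidinopyridine takes over the acyl group, iPr2NEt removes a C5 proton to give an acylammonium enolate that adds to the C4 ketone, and the tertiary aldolate closes onto the acylpyridinium carbon, releasing the catalyst. The closest known reaction type is the nucleophile-catalysed aldol-lactonization (bis-cyclization) of keto acids to cyclopentane-fused β-lactones. The cyclopentane closes by a 5-(enolexo)-exo-trig aldol addition that forms C4–C5, and the oxetanone by a 4-exo-trig acyl substitution that is irreversible and so removes the retro-aldol problem of a ketone acceptor. C4 is controlled by the lactone itself, since only the aldolate with its oxygen cis to C6 can ring-close, and C5 is controlled by the adjacent quaternary C1, whose large silyloxy(dioxolanyl)methyl branch should force the acylammonium end of the enolate to the face of the small methyl group. The step needs face selectivity at C5 (C6 cis to the C1 methyl, the relation that later becomes the trans ring fusion) and chemoselective enolization of the acid beside the ketone; the first is secured by the size difference of the two C1 substituents, the second by enolization through the activated acylammonium only, and the silyl ether on C10 keeps that oxygen from capturing C6.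

**Step 7**
Reactants: 10 β-lactone
Product: 11 (1R,2R,5S)-5-{(S)-[(tert-butyldimethylsilyl)oxy][(4R)-2,2-dimethyl-1,3-dioxolan-4-yl]methyl}-2-hydroxy-N-methoxy-N,5-dimethyl-2-(propan-2-yl)cyclopentane-1-carboxamide
Conditions: MeNH(OMe)·HCl, Me3Al, CH2Cl2, 0 °C → rt; aq. potassium sodium tartrate
Reagents that add atoms: N,O-dimethylhydroxylamine hydrochloride, Cl.CNOC
Why: Aminolysis of the strained β-lactone at its acyl carbon by the aluminium amide (Weinreb amide formation; attack at the fully substituted C4 is impossible) should free the tertiary C4 hydroxyl with C4 and C5 unchanged.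

**Step 8**
Reactants: 11 Weinreb amide
Product: 12 (1R,2R,5S)-5-{(1S,2R)-1-[(tert-butyldimethylsilyl)oxy]-2,3-dihydroxypropyl}-2-hydroxy-N-methoxy-N,5-dimethyl-2-(propan-2-yl)cyclopentane-1-carboxamide
Conditions: AcOH/H2O (3:2), rt
Reagents that add atoms: none
Why: Mild acid hydrolysis should cleave the terminal isopropylidene acetal, which is far more labile than the hindered secondary silyl ether, the amide and the tertiary alcohol; no stereocentre is touched.

**Step 9**
Reactants: 12 triol
Product: 13 (1R,2R,5S)-5-{(1R)-1-[(tert-butyldimethylsilyl)oxy]prop-2-en-1-yl}-2-hydroxy-N-methoxy-N,5-dimethyl-2-(propan-2-yl)cyclopentane-1-carboxamide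
Conditions: PPh3, I2, imidazole, toluene, 80 °C
Reagents that add atoms: none
Why: Garegg–Samuelsson deoxygenation of the terminal vicinal diol (iodination of the primary carbon, then reductive anti-elimination of the neighbouring oxyphosphonium group) should give the vinyl group, removing the auxiliary stereocentre at C9 and leaving C10 untouched; the hindered tertiary alcohol is not expected to be activated.

**Step 10**
Reactants: 13 vinyl Weinreb amide; 14 2-methylallylmagnesium chloride
Product: 15 1-[(1R,2R,5S)-5-{(1R)-1-[(tert-butyldimethylsilyl)oxy]prop-2-en-1-yl}-2-hydroxy-5-methyl-2-(propan-2-yl)cyclopentyl]-3-methylbut-3-en-1-one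
Conditions: 14 (3.5 equiv), THF, −78 → −20 °C; aq. NH4Cl at −20 °C
Reagents that add atoms: none
Why: Weinreb ketone synthesis: after deprotonation of the tertiary alcohol the allylic Grignard reagent adds once to the amide, and the chelated tetrahedral adduct collapses only on the cold buffered quench, which should avoid over-addition, retro-aldol cleavage and conjugation of the β,γ-unsaturated ketone.

**Step 11**
Reactants: 15 dienyl hydroxy ketone
Product: 16 (3R,3aR,8R,8aS)-8-[(tert-butyldimethylsilyl)oxy]-3-hydroxy-6,8a-dimethyl-3-(propan-2-yl)-2,3,3a,5,8,8a-hexahydroazulen-4(1H)-one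
Conditions: second-generation Hoveyda–Grubbs catalyst RuCl2(H2IMes)(=CH-C6H4-2-OiPr) (10 mol %), 1,4-benzoquinone (20 mol %), toluene (2 mM), 80 °C
Reagents that add atoms: none
Why: Ring-closing metathesis between the vinyl group on C10 and the 1,1-disubstituted alkene should close the seven-membered ring with the trisubstituted C8=C9 alkene; the two chains are trans on the cyclopentane, so the ring fusion is trans by construction, and benzoquinone should suppress hydride-induced alkene migration.

**Step 12**
Reactants: 16 bicyclic hydroxy ketone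
Product: 17 (3R,3aS,4S,8R,8aS)-8-[(tert-butyldimethylsilyl)oxy]-6,8a-dimethyl-3-(propan-2-yl)-1,2,3,3a,4,5,8,8a-octahydroazulene-3,4-diol
Conditions: Me4NBH(OAc)3, AcOH/MeCN (1:1), −30 → −10 °C
Reagents that add atoms: none
Why: Evans–Saksena hydroxyl-directed reduction: the tertiary C4 hydroxyl binds boron and delivers hydride intramolecularly to the face of the ring ketone on which it sits (the face of the C1 methyl), so the new C6 hydroxyl should appear on the opposite face (4S in azulene numbering), and the weakly acidic medium should leave the β,γ-alkene in place.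

**Step 13**
Reactants: 17 diol; 18 benzoyl chloride
Product: 19 (3R,3aS,4S,8R,8aS)-8-[(tert-butyldimethylsilyl)oxy]-3-hydroxy-6,8a-dimethyl-3-(propan-2-yl)-1,2,3,3a,4,5,8,8a-octahydroazulen-4-yl benzoate
Conditions: pyridine, DMAP (cat.), CH2Cl2, 0 °C → rt
Reagents that add atoms: none
Why: O-Acylation should occur only at the secondary C6 hydroxyl, because the other free hydroxyl is tertiary and flanked by the isopropyl group; configuration at C6 is retained.

**Step 14**
Reactants: 19 silyl ether benzoate
Product: 20 (3R,3aS,4S,8R,8aS)-3,8-dihydroxy-6,8a-dimethyl-3-(propan-2-yl)-1,2,3,3a,4,5,8,8a-octahydroazulen-4-yl benzoate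
Conditions: HF·pyridine, pyridine, THF, 0 °C → rt
Reagents that add atoms: none
Why: Fluoride-mediated desilylation buffered with pyridine should remove the silyl ether without ionizing the allylic C10–O bond or moving the benzoate.

**Step 15**
Reactants: 20 allylic alcohol; 21 angelic acid
Product: 23 (3R,3aS,4S,8R,8aS)-3-hydroxy-6,8a-dimethyl-8-{[(2Z)-2-methylbut-2-enoyl]oxy}-3-(propan-2-yl)-1,2,3,3a,4,5,8,8a-octahydroazulen-4-yl benzoate, via angelic 2,4,6-trichlorobenzoic anhydride 22 (not isolated)
Conditions: 21, 2,4,6-trichlorobenzoyl chloride, Et3N, toluene, rt; then 20, toluene, 80 °C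
Reagents that add atoms: none
Why: Yamaguchi-type esterification through the preformed mixed anhydride without a nucleophilic catalyst, conditions under which Z-2-methylbut-2-enoates should form without isomerization to the E isomer; only the secondary allylic C10 hydroxyl can react, with retention at C10.

**Compound list**

1 | geranyl acetate, (2E)-3,7-dimethylocta-2,6-dien-1-yl acetate | CC(=CCC/C(=C/COC(C)=O)/C)C | starting material
2 | 2-[(2E)-3,7-dimethylocta-2,6-dien-1-yl]-4,4,5,5-tetramethyl-1,3,2-dioxaborolane | CC(=CCC/C(=C/CB1OC(C)(C)C(C)(C)O1)/C)C | intermediate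
3 | (R)-2,2-dimethyl-1,3-dioxolane-4-carbaldehyde | CC1(C)OC[C@@H](O1)C=O | starting material
4 | (1S,2S)-1-[(4R)-2,2-dimethyl-1,3-dioxolan-4-yl]-2-ethenyl-2,6-dimethylhept-5-en-1-ol | CC1(C)OC[C@@H](O1)[C@@H](O)[C@](C)(C=C)CCC=C(C)C | intermediate
5 | TBS ether of 4 | CC1(C)OC[C@@H](O1)[C@@H](O[Si](C)(C)C(C)(C)C)[C@](C)(C=C)CCC=C(C)C | intermediate
6 | bis(alkylborane) of 5 (idealized monomer, BH2 on the former vinyl terminus and on the former alkene CH) | CC1(C)OC[C@@H](O1)[C@@H](O[Si](C)(C)C(C)(C)C)[C@](C)(CCB)CCC(B)C(C)C | intermediate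
7 | (3S)-3-{(S)-[(tert-butyldimethylsilyl)oxy][(4R)-2,2-dimethyl-1,3-dioxolan-4-yl]methyl}-3,7-dimethyloctane-1,6-diol | CC1(C)OC[C@@H](O1)[C@@H](O[Si](C)(C)C(C)(C)C)[C@](C)(CCO)CCC(O)C(C)C | intermediate
8 | (3S)-3-{(S)-[(tert-butyldimethylsilyl)oxy][(4R)-2,2-dimethyl-1,3-dioxolan-4-yl]methyl}-3,7-dimethyl-6-oxooctanoic acid | CC1(C)OC[C@@H](O1)[C@@H](O[Si](C)(C)C(C)(C)C)[C@](C)(CC(=O)O)CCC(=O)C(C)C | intermediate
9 | mixed anhydride of 8 with p-toluenesulfonic acid | CC1(C)OC[C@@H](O1)[C@@H](O[Si](C)(C)C(C)(C)C)[C@](C)(CC(=O)OS(=O)(=O)c2ccc(C)cc2)CCC(=O)C(C)C | intermediate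
10 | (1R,2S,5R)-2-{(S)-[(tert-butyldimethylsilyl)oxy][(4R)-2,2-dimethyl-1,3-dioxolan-4-yl]methyl}-2-methyl-5-(propan-2-yl)-6-oxabicyclo[3.2.0]heptan-7-one | CC(C)[C@]12CC[C@](C)([C@H](O[Si](C)(C)C(C)(C)C)[C@H]3COC(C)(C)O3)[C@H]1C(=O)O2 | intermediate
11 | (1R,2R,5S)-5-{(S)-[(tert-butyldimethylsilyl)oxy][(4R)-2,2-dimethyl-1,3-dioxolan-4-yl]methyl}-2-hydroxy-N-methoxy-N,5-dimethyl-2-(propan-2-yl)cyclopentane-1-carboxamide | CON(C)C(=O)[C@H]1[C@](O)(C(C)C)CC[C@]1(C)[C@H](O[Si](C)(C)C(C)(C)C)[C@H]2COC(C)(C)O2 | intermediate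
12 | (1R,2R,5S)-5-{(1S,2R)-1-[(tert-butyldimethylsilyl)oxy]-2,3-dihydroxypropyl}-2-hydroxy-N-methoxy-N,5-dimethyl-2-(propan-2-yl)cyclopentane-1-carboxamide | CON(C)C(=O)[C@H]1[C@](O)(C(C)C)CC[C@]1(C)[C@H](O[Si](C)(C)C(C)(C)C)[C@H](O)CO | intermediate
13 | (1R,2R,5S)-5-{(1R)-1-[(tert-butyldimethylsilyl)oxy]prop-2-en-1-yl}-2-hydroxy-N-methoxy-N,5-dimethyl-2-(propan-2-yl)cyclopentane-1-carboxamide | CON(C)C(=O)[C@H]1[C@](O)(C(C)C)CC[C@]1(C)[C@H](O[Si](C)(C)C(C)(C)C)C=C | intermediate
14 | 2-methylallylmagnesium chloride | CC(=C)C[Mg]Cl | starting material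
15 | 1-[(1R,2R,5S)-5-{(1R)-1-[(tert-butyldimethylsilyl)oxy]prop-2-en-1-yl}-2-hydroxy-5-methyl-2-(propan-2-yl)cyclopentyl]-3-methylbut-3-en-1-one | CC(=C)CC(=O)[C@H]1[C@](O)(C(C)C)CC[C@]1(C)[C@H](O[Si](C)(C)C(C)(C)C)C=C | intermediate
16 | (3R,3aR,8R,8aS)-8-[(tert-butyldimethylsilyl)oxy]-3-hydroxy-6,8a-dimethyl-3-(propan-2-yl)-2,3,3a,5,8,8a-hexahydroazulen-4(1H)-one | CC(C)(C)[Si](C)(C)O[C@@H]1C=C(C)CC(=O)[C@@H]2[C@]1(C)CC[C@@]2(O)C(C)C | intermediate
17 | (3R,3aS,4S,8R,8aS)-8-[(tert-butyldimethylsilyl)oxy]-6,8a-dimethyl-3-(propan-2-yl)-1,2,3,3a,4,5,8,8a-octahydroazulene-3,4-diol | CC(C)(C)[Si](C)(C)O[C@@H]1C=C(C)C[C@H](O)[C@@H]2[C@]1(C)CC[C@@]2(O)C(C)C | intermediate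
18 | benzoyl chloride | O=C(Cl)c1ccccc1 | starting material
19 | (3R,3aS,4S,8R,8aS)-8-[(tert-butyldimethylsilyl)oxy]-3-hydroxy-6,8a-dimethyl-3-(propan-2-yl)-1,2,3,3a,4,5,8,8a-octahydroazulen-4-yl benzoate | CC(C)(C)[Si](C)(C)O[C@@H]1C=C(C)C[C@H](OC(=O)c3ccccc3)[C@@H]2[C@]1(C)CC[C@@]2(O)C(C)C | intermediate
20 | (3R,3aS,4S,8R,8aS)-3,8-dihydroxy-6,8a-dimethyl-3-(propan-2-yl)-1,2,3,3a,4,5,8,8a-octahydroazulen-4-yl benzoate | O[C@@H]1C=C(C)C[C@H](OC(=O)c3ccccc3)[C@@H]2[C@]1(C)CC[C@@]2(O)C(C)C | intermediate
21 | angelic acid, (2Z)-2-methylbut-2-enoic acid | C/C=C(/C)C(=O)O | starting material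
22 | angelic 2,4,6-trichlorobenzoic anhydride | C/C=C(/C)C(=O)OC(=O)c1c(Cl)cc(Cl)cc1Cl | intermediate
23 | (3R,3aS,4S,8R,8aS)-3-hydroxy-6,8a-dimethyl-8-{[(2Z)-2-methylbut-2-enoyl]oxy}-3-(propan-2-yl)-1,2,3,3a,4,5,8,8a-octahydroazulen-4-yl benzoate | C/C=C(/C)C(=O)O[C@@H]1C=C(C)C[C@H](OC(=O)c2ccccc2)[C@@H]2[C@]1(C)CC[C@@]2(O)C(C)C | target

**Step count**

Total steps: 15. Longest linear sequence: 15 steps (1 → 23); compounds 3, 14, 18 and 21 enter as single building blocks.

**Steps most likely to fail**

Step 6. The addition of the ammonium enolate to the hindered isopropyl ketone may be slower than self-condensation of the activated acid, or the two enolate faces may not be told apart well enough by C1. The fallback replaces the aldol-lactonization by a chelated thioester aldol. It sets out from 8: coupling with thiophenol (DCC, DMAP cat., CH2Cl2) should give the S-phenyl thioester F1. Soft enolization with MgBr2·OEt2 and iPr2NEt (CH2Cl2, rt) should then close the ring under equilibrating, magnesium-chelated conditions to the cis β-hydroxy thioester F2; the chelate holds the C4 oxygen cis to C6 and equilibration places C6 trans to the large C1 branch. Treatment of F2 with MeNH(OMe)·HCl and iPrMgCl (THF, −20 °C) should give Weinreb amide 11, where the route is rejoined.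

Step 11. Ring closure between the hindered allylic silyl ether alkene and the 1,1-disubstituted alkene may be slow, with catalyst decay and migration of the alkene into conjugation with the ketone. The fallback uses hydroxyl-assisted metathesis and a re-ordered end game. It sets out from 15: HF·pyridine should give the desilylated dienyl hydroxy ketone F3, whose ring-closing metathesis (same catalyst, CH2Cl2, 40 °C) is expected to be faster and should give the bicyclic dihydroxy ketone F4. Acylation of its only secondary hydroxyl with mixed anhydride 22 should give the C10 angelate ketone F5, and Me4NBH(OAc)3 reduction (directed by the C4 hydroxyl as in step 12) should give the C10 angelate diol F6. Benzoylation with 18 (pyridine, DMAP) comes back to the route at the target 23.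

Step 15. Acylation of the neopentylic allylic C10 hydroxyl may be sluggish, with Z to E isomerization of the acyl donor on prolonged heating. The fallback builds the Z-alkene on the ester. It sets out from 20: esterification with 2-[bis(2,2,2-trifluoroethoxy)phosphoryl]propanoic acid (DCC, DMAP, CH2Cl2) should give the C10 phosphonopropanoate F7. Still–Gennari olefination with acetaldehyde (KN(SiMe3)2, 18-crown-6, THF, −78 °C, extra base for the tertiary hydroxyl) should give the Z-2-methylbut-2-enoate, which is the target 23.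

**Further compounds**

F1 | step 6 | S-phenyl thioester of 8 | CC1(C)OC[C@@H](O1)[C@@H](O[Si](C)(C)C(C)(C)C)[C@](C)(CC(=O)Sc2ccccc2)CCC(=O)C(C)C
F2 | step 6 | S-phenyl (1R,2R,5S)-5-{(S)-[(tert-butyldimethylsilyl)oxy][(4R)-2,2-dimethyl-1,3-dioxolan-4-yl]methyl}-2-hydroxy-5-methyl-2-(propan-2-yl)cyclopentane-1-carbothioate | O=C(Sc3ccccc3)[C@H]1[C@](O)(C(C)C)CC[C@]1(C)[C@H](O[Si](C)(C)C(C)(C)C)[C@H]2COC(C)(C)O2
F3 | step 11 | 1-[(1R,2R,5S)-2-hydroxy-5-[(1R)-1-hydroxyprop-2-en-1-yl]-5-methyl-2-(propan-2-yl)cyclopentyl]-3-methylbut-3-en-1-one | CC(=C)CC(=O)[C@H]1[C@](O)(C(C)C)CC[C@]1(C)[C@H](O)C=C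
F4 | step 11 | (3R,3aR,8R,8aS)-3,8-dihydroxy-6,8a-dimethyl-3-(propan-2-yl)-2,3,3a,5,8,8a-hexahydroazulen-4(1H)-one | O[C@@H]1C=C(C)CC(=O)[C@@H]2[C@]1(C)CC[C@@]2(O)C(C)C
F5 | step 11 | (3R,3aR,8R,8aS)-3-hydroxy-6,8a-dimethyl-4-oxo-3-(propan-2-yl)-1,2,3,3a,4,5,8,8a-octahydroazulen-8-yl (2Z)-2-methylbut-2-enoate, C10 angelate ketone | C/C=C(/C)C(=O)O[C@@H]1C=C(C)CC(=O)[C@@H]2[C@]1(C)CC[C@@]2(O)C(C)C
F6 | step 11 | C10 angelate of the C4,C6-diol (6-debenzoyl target) | C/C=C(/C)C(=O)O[C@@H]1C=C(C)C[C@H](O)[C@@H]2[C@]1(C)CC[C@@]2(O)C(C)C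
F7 | step 15 | C10 2-[bis(2,2,2-trifluoroethoxy)phosphoryl]propanoate of 20 (epimers at the phosphonate carbon) | CC(P(=O)(OCC(F)(F)F)OCC(F)(F)F)C(=O)O[C@@H]1C=C(C)C[C@H](OC(=O)c2ccccc2)[C@@H]2[C@]1(C)CC[C@@]2(O)C(C)C
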